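**Plan**

- Cuts (hexahydronaphthalen-2(1H)-one numbering): both C–Br bonds go back to C–OH with inversion. Ring A and ring B are cut together at C1–C2 and C4a–C8a. The butenolide so exposed is cut at Cα–Cβ and O–Cγ into a C10 acid and a C10 epoxy iodide. The cyclopentane is cut at its C1–C2 bond.
- Enabling feature: ring A is a 4-hydroxycyclohex-2-en-1-one (C2=O, C3=C4, C4a–OH), the opened form of a 1-silyloxy-7-oxabicyclo[2.2.1]hept-2-ene. Furan atoms C2, C3, C4, C4a and the ring oxygen supply the diene; the isopropenyl ketone C1=C8a–C8(=O), held to C4a through C5–C6–C7, supplies the dienophile.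
- Forward order: cyclopentane (radical 5-exo closure of epoxy-geranate), side chain from geranyl acetate, union by dianion alkylation and lactonisation, butenolide, rings A and B in one operation, then the ring B bromide.
- Stereochemistry: Shi epoxidation sets the cyclopentane carbinol carbon, the radical cyclisation relays it to the quaternary carbon, and inversion gives the bromide. Sharpless epoxidation sets C5, which steers the cycloaddition (exo tether gives the trans fusion at C4a/C8a). Chelation-controlled reduction and inversion set C8.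

Key step: step 14

Remark: the CH(OSi) carbon of 8–17 is racemic and the lactone α-carbon of 13–15 is unselective; both centres are erased in steps 11 and 13, so these compounds are carried as epimer mixtures and their SMILES leave those centres undefined.

**Route**

Step 1
Reactants: 1 methyl (2E)-3,7-dimethylocta-2,6-dienoate (methyl geranate)
Product: 2 methyl (2E)-5-[(2S)-3,3-dimethyloxiran-2-yl]-3-methylpent-2-enoate
Conditions: L-fructose-derived Shi ketone (30 mol %), KHSO5 (as Oxone, 2KHSO5·KHSO4·K2SO4), K2CO3, Bu4NHSO4, MeCN/dimethoxymethane/aq. Na2B4O7 buffer, 0 °C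
Reagents that add atoms: potassium peroxymonosulfate KHSO5, [K+].[O-]S(=O)(=O)OO
Why: Shi asymmetric epoxidation, in which the chiral dioxirane attacks only the electron-rich 6,7-alkene (the enoate is deactivated) through the spiro transition state and should set the (S) epoxide carbon.

Step 2
Reactants: 2 methyl (2E)-5-[(2S)-3,3-dimethyloxiran-2-yl]-3-methylpent-2-enoate
Product: 3 methyl 2-[(1R,3S)-3-hydroxy-1,2,2-trimethylcyclopentyl]acetate
Conditions: Cp2TiCl2 (10 mol %), Zn dust, 2,4,6-collidine hydrochloride, THF, rt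
Reagents that add atoms: none
Why: Nugent–RajanBabu epoxide opening by Cp2TiCl (trivalent titanium) gives the β-titanoxy tertiary radical, which closes 5-exo-trig onto the enoate β-carbon through a Beckwith–Houk chair with the titanoxy group pseudo-equatorial, so the acetate arm on the new quaternary carbon should end trans to oxygen (the α-ester radical is reduced and protonated by collidinium; any cis epimer lactonises and is separable).

Step 3
Reactants: 3 methyl 2-[(1R,3S)-3-hydroxy-1,2,2-trimethylcyclopentyl]acetate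
Product: 5 methyl 2-[(1R,3R)-3-bromo-1,2,2-trimethylcyclopentyl]acetate, via cyclopentyl triflate 4 (not isolated)
Conditions: Tf2O, pyridine, CH2Cl2, −40 °C; then Bu4NBr, toluene, −40 °C to rt
Reagents that add atoms: tetrabutylammonium bromide, CCCC[N+](CCCC)(CCCC)CCCC.[Br-]
Why: Triflation and SN2 displacement by soluble bromide in a non-ionising medium should invert the carbinol carbon, so the bromide ends cis to the acetate arm as in the target.

Step 4
Reactants: 5 methyl 2-[(1R,3R)-3-bromo-1,2,2-trimethylcyclopentyl]acetate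
Product: 6 2-[(1R,3R)-3-bromo-1,2,2-trimethylcyclopentyl]acetic acid
Conditions: LiOH, THF/MeOH/H2O, rt; then 1 M HCl
Reagents that add atoms: lithium hydroxide, [Li+].[OH-]
Why: Saponification of an unhindered CH2CO2Me ester, under which the neopentyl-type secondary bromide should resist substitution and elimination.

Step 5
Reactants: 7 (2E)-3,7-dimethylocta-2,6-dien-1-yl acetate (geranyl acetate)
Product: 8 (2E)-5-(3,3-dimethyloxiran-2-yl)-3-methylpent-2-en-1-yl acetate (racemic)
Conditions: mCPBA, CH2Cl2, 0 °C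
Reagents that add atoms: 3-chloroperoxybenzoic acid, OOC(=O)c1cccc(Cl)c1
Why: Prilezhaev epoxidation selects the more electron-rich 6,7-alkene because the 2,3-alkene is deactivated by the allylic acetate; the racemic centre later becomes a ketone.

Step 6
Reactants: 8 (2E)-5-(3,3-dimethyloxiran-2-yl)-3-methylpent-2-en-1-yl acetate
Product: 9 (2E)-6-(tert-butyldimethylsilyloxy)-3,7-dimethylocta-2,7-dien-1-yl acetate (racemic)
Conditions: TBSOTf, DBU, toluene, −78 °C to rt
Reagents that add atoms: tert-butyldimethylsilyl triflate, CC(C)(C)[Si](C)(C)OS(=O)(=O)C(F)(F)F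
Why: Silyl triflate/amidine isomerisation of a trisubstituted epoxide to an allylic silyl ether, in which the silylated epoxide opens at the tertiary carbon and DBU removes a methyl proton to give the isopropenyl carbinol as its silyl ether.

Step 7
Reactants: 9 (2E)-6-(tert-butyldimethylsilyloxy)-3,7-dimethylocta-2,7-dien-1-yl acetate
Product: 10 (2E)-6-(tert-butyldimethylsilyloxy)-3,7-dimethylocta-2,7-dien-1-ol (racemic)
Conditions: K2CO3 (cat.), MeOH, 0 °C
Reagents that add atoms: none
Why: Base-catalysed transesterification removes the allylic acetate and leaves the secondary silyl ether untouched.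

Step 8
Reactants: 10 (2E)-6-(tert-butyldimethylsilyloxy)-3,7-dimethylocta-2,7-dien-1-ol
Product: 11 [(2R,3R)-3-[3-(tert-butyldimethylsilyloxy)-4-methylpent-4-en-1-yl]-3-methyloxiran-2-yl]methanol
Conditions: Ti(OiPr)4, D-(−)-diethyl tartrate, t-BuOOH, 4 Å molecular sieves, CH2Cl2, −20 °C
Reagents that add atoms: tert-butyl hydroperoxide, CC(C)(C)OO
Why: Sharpless asymmetric epoxidation of the (E)-allylic alcohol with the D-tartrate should give the (2R,3R)-epoxide and so fix the tertiary C–O carbon (later C5); the isopropenyl alkene has no free allylic hydroxyl and is not touched.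

Step 9
Reactants: 11 [(2R,3R)-3-[3-(tert-butyldimethylsilyloxy)-4-methylpent-4-en-1-yl]-3-methyloxiran-2-yl]methanol
Product: 12 (2S,3R)-3-[3-(tert-butyldimethylsilyloxy)-4-methylpent-4-en-1-yl]-2-(iodomethyl)-3-methyloxirane
Conditions: I2, PPh3, imidazole, CH2Cl2, 0 °C
Reagents that add atoms: iodine, II
Why: Appel-type (Garegg–Samuelsson) iodination of the primary alcohol under buffered conditions that leave the epoxide and its configuration intact.

Step 10
Reactants: 6 2-[(1R,3R)-3-bromo-1,2,2-trimethylcyclopentyl]acetic acid; 12 (2S,3R)-3-[3-(tert-butyldimethylsilyloxy)-4-methylpent-4-en-1-yl]-2-(iodomethyl)-3-methyloxirane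
Product: 14 (5S)-3-[(1R,3R)-3-bromo-1,2,2-trimethylcyclopentyl]-5-[(2R)-5-(tert-butyldimethylsilyloxy)-2-hydroxy-6-methylhept-6-en-2-yl]oxolan-2-one, via lithium epoxy carboxylate 13 (not isolated)
Conditions: 6, LiN(iPr)2 (2.1 equiv), THF, −78 to −20 °C; 12, DMPU, −78 °C to rt; then 50 °C; aq. NH4Cl
Reagents that add atoms: none
Why: Alkylation of the carboxylic acid dianion at the primary iodide (SN2) and 5-exo-tet opening of the epoxide at its secondary carbon by the carboxylate (inversion there) should give the γ-lactone and free the tertiary alcohol with its configuration unchanged.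

Step 11
Reactants: 14 (5S)-3-[(1R,3R)-3-bromo-1,2,2-trimethylcyclopentyl]-5-[(2R)-5-(tert-butyldimethylsilyloxy)-2-hydroxy-6-methylhept-6-en-2-yl]oxolan-2-one
Product: 16 (5S)-3-[(1R,3R)-3-bromo-1,2,2-trimethylcyclopentyl]-5-[(2R)-5-(tert-butyldimethylsilyloxy)-2-hydroxy-6-methylhept-6-en-2-yl]furan-2(5H)-one, via α-phenylselanyl lactone 15 (not isolated)
Conditions: LiN(iPr)2 (2.2 equiv), THF, −78 °C; PhSeBr; AcOH, then 30% H2O2, 0 °C to rt
Reagents that add atoms: none
Why: Selenation of the lactone enolate and selenoxide syn-elimination, which can only run towards the ring CH2 because the cyclopentyl carbon is quaternary, should give the α-substituted butenolide.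

Step 12
Reactants: 16 (5S)-3-[(1R,3R)-3-bromo-1,2,2-trimethylcyclopentyl]-5-[(2R)-5-(tert-butyldimethylsilyloxy)-2-hydroxy-6-methylhept-6-en-2-yl]furan-2(5H)-one
Product: 17 (5S)-3-[(1R,3R)-3-bromo-1,2,2-trimethylcyclopentyl]-5-[(2R)-2,5-dihydroxy-6-methylhept-6-en-2-yl]furan-2(5H)-one
Conditions: HF·pyridine, THF, 0 °C to rt
Reagents that add atoms: none
Why: Fluoride cleavage of the secondary silyl ether under weakly acidic conditions that do not deprotonate the butenolide.

Step 13
Reactants: 17 (5S)-3-[(1R,3R)-3-bromo-1,2,2-trimethylcyclopentyl]-5-[(2R)-2,5-dihydroxy-6-methylhept-6-en-2-yl]furan-2(5H)-one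
Product: 18 (5S)-3-[(1R,3R)-3-bromo-1,2,2-trimethylcyclopentyl]-5-[(2R)-2-hydroxy-6-methyl-5-oxohept-6-en-2-yl]furan-2(5H)-one
Conditions: Dess–Martin periodinane, CH2Cl2, 0 °C
Reagents that add atoms: none
Why: Dess–Martin oxidation of the secondary allylic alcohol gives the isopropenyl ketone (the dienophile), while the tertiary alcohol and the butenolide are inert.

Step 14
Reactants: 18 (5S)-3-[(1R,3R)-3-bromo-1,2,2-trimethylcyclopentyl]-5-[(2R)-2-hydroxy-6-methyl-5-oxohept-6-en-2-yl]furan-2(5H)-one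
Product: 22 (4aR,5R,8aS)-3-[(1R,3R)-3-bromo-1,2,2-trimethylcyclopentyl]-4a,5-dihydroxy-5,8a-dimethyl-4a,5,6,7-tetrahydronaphthalene-2,8(1H,8aH)-dione, via bis-silylated silyloxyfuran 19 (not isolated), via oxanorbornene cycloadduct 20 (not isolated), via bis(trimethylsilyl) ether 21 (not isolated)
Conditions: Me3SiCl, Et3N, DMAP (cat.), CH2Cl2, 0 °C to rt; toluene, 80 °C; then 1 M HCl, THF, 0 °C
Reagents that add atoms: none
Why: Proposed new method: Et3N/Me3SiCl should enolise only the butenolide (its γ-C–H gives an aromatic furanolate, whereas the ketone needs far harsher silylation) to silyloxyfuran 19, whose diene (furan C2 to C5) adds suprafacially across the tethered isopropenyl ketone to the 1-silyloxy-7-oxanorbornene 20; push from the silyloxy oxygen then breaks the bridge C–O bond of this bridgehead ketal, the silyl group passes to the angular alkoxide and enone 21 forms irreversibly, so furan cycloreversion cannot drain the adduct. The closest known reactions are the intermolecular Diels–Alder additions of 2-silyloxyfurans to electron-poor alkenes, whose adducts open to 4-hydroxycyclohex-2-enones, and the intramolecular furan Diels–Alder reaction of enones held to the furan by four atoms; their combination in one substrate is new. Ring B closes as the tether ring of a type 1 intramolecular cycloaddition (six-membered, bond from furan C5 to the enone α-carbon), and ring A is the new six-membered ring of the [4+2] event (second bond from furan C2 to the enone CH2). The two angular centres arise together: an exo tether (syn to the oxygen bridge, usual for furans tethered at the diene terminus and favoured by the α-methyl group of the dienophile) places the angular methyl anti to the bridging oxygen and gives the trans fusion, and the face is set by the tertiary carbinol carbon, whose CH3 takes the pseudo-equatorial and whose OSiMe3 the pseudo-axial site of the chair-like tether, avoiding a 1,3-diaxial CH3/CH3 contact and keeping the two C–O dipoles anti. The step needs the tether to override the polarity preference of the silyloxyfuran (C5 would rather attack the enone CH2 in a seven-membered Mukaiyama–Michael closure), which the neutral, Lewis-acid-free thermal conditions and the six- versus seven-membered ring size should secure.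

Step 15
Reactants: 22 (4aR,5R,8aS)-3-[(1R,3R)-3-bromo-1,2,2-trimethylcyclopentyl]-4a,5-dihydroxy-5,8a-dimethyl-4a,5,6,7-tetrahydronaphthalene-2,8(1H,8aH)-dione
Product: 23 (4aR,5R,8R,8aR)-3-[(1R,3R)-3-bromo-1,2,2-trimethylcyclopentyl]-4a,5,8-trihydroxy-5,8a-dimethyl-4a,5,6,7,8,8a-hexahydronaphthalen-2(1H)-one
Conditions: Et2BOMe, THF/MeOH (4:1), −78 °C; NaBH4; AcOH, then MeOH (evaporation)
Reagents that add atoms: none
Why: Narasaka–Prasad reduction, in which the diethylboron chelate between the axial angular hydroxyl and the β-ketone activates only this carbonyl (the enone cannot chelate) and shields its upper face, so hydride should enter equatorially and give the axial alcohol syn to the angular OH.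

Step 16
Reactants: 23 (4aR,5R,8R,8aR)-3-[(1R,3R)-3-bromo-1,2,2-trimethylcyclopentyl]-4a,5,8-trihydroxy-5,8a-dimethyl-4a,5,6,7,8,8a-hexahydronaphthalen-2(1H)-one
Product: 25 (4aR,5R,8S,8aS)-8-bromo-3-[(1R,3R)-3-bromo-1,2,2-trimethylcyclopentyl]-4a,5-dihydroxy-5,8a-dimethyl-4a,5,6,7,8,8a-hexahydronaphthalen-2(1H)-one, via axial C8 triflate 24 (not isolated)
Conditions: Tf2O, pyridine, CH2Cl2, −78 °C; then Bu4NBr, −78 °C to rt
Reagents that add atoms: tetrabutylammonium bromide, CCCC[N+](CCCC)(CCCC)CCCC.[Br-]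
Why: Selective triflation of the only secondary alcohol and SN2 displacement by bromide with inversion should turn the axial C–O bond into the equatorial C–Br bond; the angular hydroxyl is syn to the leaving group and cannot displace it.

**Compound list**

1 | methyl (2E)-3,7-dimethylocta-2,6-dienoate (methyl geranate) | CC(C)=CCC/C(C)=C/C(=O)OC | starting material
2 | methyl (2E)-5-[(2S)-3,3-dimethyloxiran-2-yl]-3-methylpent-2-enoate | CC1(C)[C@@H](O1)CC/C(C)=C/C(=O)OC | intermediate
3 | methyl 2-[(1R,3S)-3-hydroxy-1,2,2-trimethylcyclopentyl]acetate | CC1(C)[C@@H](O)CC[C@]1(C)CC(=O)OC | intermediate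
4 | methyl 2-[(1R,3S)-1,2,2-trimethyl-3-(trifluoromethylsulfonyloxy)cyclopentyl]acetate | CC1(C)[C@@H](OS(=O)(=O)C(F)(F)F)CC[C@]1(C)CC(=O)OC | intermediate (not isolated)
5 | methyl 2-[(1R,3R)-3-bromo-1,2,2-trimethylcyclopentyl]acetate | CC1(C)[C@H](Br)CC[C@]1(C)CC(=O)OC | intermediate
6 | 2-[(1R,3R)-3-bromo-1,2,2-trimethylcyclopentyl]acetic acid | CC1(C)[C@H](Br)CC[C@]1(C)CC(=O)O | intermediate
7 | (2E)-3,7-dimethylocta-2,6-dien-1-yl acetate (geranyl acetate) | CC(C)=CCC/C(C)=C/COC(C)=O | starting material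
8 | (2E)-5-(3,3-dimethyloxiran-2-yl)-3-methylpent-2-en-1-yl acetate (racemic) | CC1(C)OC1CC/C(C)=C/COC(C)=O | intermediate
9 | (2E)-6-(tert-butyldimethylsilyloxy)-3,7-dimethylocta-2,7-dien-1-yl acetate (racemic) | C=C(C)C(O[Si](C)(C)C(C)(C)C)CC/C(C)=C/COC(C)=O | intermediate
10 | (2E)-6-(tert-butyldimethylsilyloxy)-3,7-dimethylocta-2,7-dien-1-ol (racemic) | C=C(C)C(O[Si](C)(C)C(C)(C)C)CC/C(C)=C/CO | intermediate
11 | [(2R,3R)-3-[3-(tert-butyldimethylsilyloxy)-4-methylpent-4-en-1-yl]-3-methyloxiran-2-yl]methanol | OC[C@H]1O[C@]1(C)CCC(O[Si](C)(C)C(C)(C)C)C(C)=C | intermediate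
12 | (2S,3R)-3-[3-(tert-butyldimethylsilyloxy)-4-methylpent-4-en-1-yl]-2-(iodomethyl)-3-methyloxirane | IC[C@H]1O[C@]1(C)CCC(O[Si](C)(C)C(C)(C)C)C(C)=C | intermediate
13 | lithium 2-[(1R,3R)-3-bromo-1,2,2-trimethylcyclopentyl]-3-[(2R,3R)-3-[3-(tert-butyldimethylsilyloxy)-4-methylpent-4-en-1-yl]-3-methyloxiran-2-yl]propanoate | CC1(C)[C@H](Br)CC[C@]1(C)C(C[C@H]2O[C@]2(C)CCC(O[Si](C)(C)C(C)(C)C)C(C)=C)C(=O)[O-].[Li+] | intermediate (not isolated)
14 | (5S)-3-[(1R,3R)-3-bromo-1,2,2-trimethylcyclopentyl]-5-[(2R)-5-(tert-butyldimethylsilyloxy)-2-hydroxy-6-methylhept-6-en-2-yl]oxolan-2-one | CC1(C)[C@H](Br)CC[C@]1(C)C1C[C@H](OC1=O)[C@](C)(O)CCC(O[Si](C)(C)C(C)(C)C)C(C)=C | intermediate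
15 | 3-(phenylselanyl) derivative of 14 | CC1(C)[C@H](Br)CC[C@]1(C)C1([Se]c2ccccc2)C[C@H](OC1=O)[C@](C)(O)CCC(O[Si](C)(C)C(C)(C)C)C(C)=C | intermediate (not isolated)
16 | (5S)-3-[(1R,3R)-3-bromo-1,2,2-trimethylcyclopentyl]-5-[(2R)-5-(tert-butyldimethylsilyloxy)-2-hydroxy-6-methylhept-6-en-2-yl]furan-2(5H)-one | CC1(C)[C@H](Br)CC[C@]1(C)C1=C[C@H](OC1=O)[C@](C)(O)CCC(O[Si](C)(C)C(C)(C)C)C(C)=C | intermediate
17 | (5S)-3-[(1R,3R)-3-bromo-1,2,2-trimethylcyclopentyl]-5-[(2R)-2,5-dihydroxy-6-methylhept-6-en-2-yl]furan-2(5H)-one | CC1(C)[C@H](Br)CC[C@]1(C)C1=C[C@H](OC1=O)[C@](C)(O)CCC(O)C(C)=C | intermediate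
18 | (5S)-3-[(1R,3R)-3-bromo-1,2,2-trimethylcyclopentyl]-5-[(2R)-2-hydroxy-6-methyl-5-oxohept-6-en-2-yl]furan-2(5H)-one | CC1(C)[C@H](Br)CC[C@]1(C)C1=C[C@H](OC1=O)[C@](C)(O)CCC(=O)C(C)=C | intermediate
19 | 3-[(1R,3R)-3-bromo-1,2,2-trimethylcyclopentyl]-5-[(2R)-6-methyl-5-oxo-2-(trimethylsilyloxy)hept-6-en-2-yl]-2-(trimethylsilyloxy)furan | CC1(C)[C@H](Br)CC[C@]1(C)c1cc(oc1O[Si](C)(C)C)[C@](C)(O[Si](C)(C)C)CCC(=O)C(C)=C | intermediate (not isolated)
20 | tether-exo cycloadduct: 1-(trimethylsilyloxy)-7-oxabicyclo[2.2.1]hept-2-ene with the bridging oxygen joining C2 and C4a, fused to the 2-methylcyclohexanone ring bearing C5 OSiMe3 | CC1(C)[C@H](Br)CC[C@]1(C)C1=C[C@@]23O[C@]1(O[Si](C)(C)C)C[C@]2(C)C(=O)CC[C@@]3(C)O[Si](C)(C)C | intermediate (not isolated)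
21 | 4a,5-bis(trimethylsilyl) ether of 22 | CC1(C)[C@H](Br)CC[C@]1(C)C1=C[C@]2(O[Si](C)(C)C)[C@](C)(O[Si](C)(C)C)CCC(=O)[C@@]2(C)CC1=O | intermediate (not isolated)
22 | (4aR,5R,8aS)-3-[(1R,3R)-3-bromo-1,2,2-trimethylcyclopentyl]-4a,5-dihydroxy-5,8a-dimethyl-4a,5,6,7-tetrahydronaphthalene-2,8(1H,8aH)-dione | CC1(C)[C@H](Br)CC[C@]1(C)C1=C[C@]2(O)[C@](C)(O)CCC(=O)[C@@]2(C)CC1=O | intermediate
23 | (4aR,5R,8R,8aR)-3-[(1R,3R)-3-bromo-1,2,2-trimethylcyclopentyl]-4a,5,8-trihydroxy-5,8a-dimethyl-4a,5,6,7,8,8a-hexahydronaphthalen-2(1H)-one | CC1(C)[C@H](Br)CC[C@]1(C)C1=C[C@]2(O)[C@](C)(O)CC[C@@H](O)[C@@]2(C)CC1=O | intermediate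
24 | 8-O-trifluoromethylsulfonyl derivative of 23 | CC1(C)[C@H](Br)CC[C@]1(C)C1=C[C@]2(O)[C@](C)(O)CC[C@@H](OS(=O)(=O)C(F)(F)F)[C@@]2(C)CC1=O | intermediate (not isolated)
25 | (4aR,5R,8S,8aS)-8-bromo-3-[(1R,3R)-3-bromo-1,2,2-trimethylcyclopentyl]-4a,5-dihydroxy-5,8a-dimethyl-4a,5,6,7,8,8a-hexahydronaphthalen-2(1H)-one | CC1(C)[C@H](Br)CC[C@]1(C)C1=C[C@]2(O)[C@](C)(O)CC[C@H](Br)[C@@]2(C)CC1=O | target

**Counts and risks**

Total step count: 16. Longest linear sequence: 12 steps (7 to 25: steps 5–9, then 10–16).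

Steps most likely to fail:

1. Step 14. Enolisation may not stay on the butenolide. The silyloxyfuran may attack the enone CH2 through C5 (seven-membered Mukaiyama–Michael closure) or fail to cyclise in the orientation the tether demands. Wrong exo/endo or facial choice would give ring-fusion or C5 epimers. Fallback without cycloaddition, from 18 back to 22, built from known reaction types:
   - 18 is silylated as in step 14 at 0 °C, and crude 19 is oxidised with dimethyldioxirane (acetone, −78 °C) to the γ-hydroxybutenolide F1.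
   - PhSSiMe3 with catalytic Bu4NF adds to the isopropenyl ketone and gives the β-phenylthio silyl enol ether F2 (not isolated).
   - With BF3·OEt2 (CH2Cl2, −78 °C), F2 captures the furanone oxocarbenium ion formed from the hemiketal in a six-membered Mukaiyama-type closure. This gives the spiro-butenolide sulfide F3 and makes the C4a–C8a bond; the relative configuration of the two new centres would rest on the same chair preference and would have to be confirmed.
   - mCPBA gives the sulfone F4.
   - LiN(SiMe3)2 generates the α-sulfonyl carbanion, which acylates on the lactone carbonyl and opens it to the β-keto sulfone F5 (C1–C2 bond).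
   - SmI2 (divalent samarium) in THF/MeOH at −78 °C removes the sulfonyl group and gives 22.

2. Step 16. The axial neopentyl triflate may ionise (methyl shift, elimination), or the C5 hydroxyl may capture C8 across the ring, before bromide substitutes. Fallback from 23 back to 25: SOCl2/imidazole closes the syn-1,3-diol (angular OH and C8 OH) to the cyclic sulfite F6. RuCl3 (cat.)/NaIO4 oxidises it to the cyclic sulfate F7, which cannot ionise freely and ties up the angular oxygen. LiBr in DMF opens it at the secondary carbon with inversion to the bromo hydrogen sulfate F8 (not isolated). Catalytic H2SO4 in wet THF hydrolyses the sulfate ester to 25.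

3. Step 3. The ester carbonyl may take part in the displacement through a six-membered ring (bridged lactone or retention), and elimination may compete. Fallback from 3 back to 6, with the carbonyl removed during the substitution:
   - LiAlH4 reduces 3 to the diol F9.
   - t-BuPh2SiCl/imidazole protects the primary alcohol as the silyl ether F10.
   - Tf2O/pyridine gives the triflate F11 (not isolated), and Bu4NBr gives the bromide F12 with inversion.
   - Bu4NF frees the bromo alcohol F13.
   - TEMPO/PhI(OAc)2 in MeCN/H2O oxidises it to acid 6, so step 4 is not needed.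

**Further compounds**

F1 | step 14 | 3-[(1R,3R)-3-bromo-1,2,2-trimethylcyclopentyl]-5-hydroxy-5-[(2R)-2-hydroxy-6-methyl-5-oxohept-6-en-2-yl]furan-2(5H)-one | CC1(C)[C@H](Br)CC[C@]1(C)C1=CC(O)(OC1=O)[C@](C)(O)CCC(=O)C(C)=C
F2 | step 14 | trimethylsilyl enol ether of the 7-(phenylsulfanyl) ketone derived from F1 | CC1(C)[C@H](Br)CC[C@]1(C)C1=CC(O)(OC1=O)[C@](C)(O)CCC(O[Si](C)(C)C)=C(C)CSc1ccccc1
F3 | step 14 | 3-[(1R,3R)-3-bromo-1,2,2-trimethylcyclopentyl]-6-hydroxy-6,10-dimethyl-10-[(phenylsulfanyl)methyl]-1-oxaspiro[4.5]dec-3-ene-2,9-dione (configuration as in 22) | CC1(C)[C@H](Br)CC[C@]1(C)C1=C[C@]2(OC1=O)[C@](C)(O)CCC(=O)[C@@]2(C)CSc1ccccc1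
F4 | step 14 | phenylsulfonyl analogue of F3 | CC1(C)[C@H](Br)CC[C@]1(C)C1=C[C@]2(OC1=O)[C@](C)(O)CCC(=O)[C@@]2(C)CS(=O)(=O)c1ccccc1
F5 | step 14 | 1-(phenylsulfonyl) derivative of 22 | CC1(C)[C@H](Br)CC[C@]1(C)C1=C[C@]2(O)[C@](C)(O)CCC(=O)[C@@]2(C)C(C1=O)S(=O)(=O)c1ccccc1
F6 | step 16 | 4a,8-cyclic sulfite of 23 | CC1(C)[C@H](Br)CC[C@]1(C)C1=C[C@]2(OS(=O)O3)[C@](C)(O)CC[C@@H]3[C@@]2(C)CC1=O
F7 | step 16 | 4a,8-cyclic sulfate of 23 | CC1(C)[C@H](Br)CC[C@]1(C)C1=C[C@]2(OS(=O)(=O)O3)[C@](C)(O)CC[C@@H]3[C@@]2(C)CC1=O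
F8 | step 16 | 4a-O-hydrogen sulfate of 25 | CC1(C)[C@H](Br)CC[C@]1(C)C1=C[C@]2(OS(=O)(=O)O)[C@](C)(O)CC[C@H](Br)[C@@]2(C)CC1=O
F9 | step 3 | (1S,3R)-3-(2-hydroxyethyl)-2,2,3-trimethylcyclopentan-1-ol | CC1(C)[C@@H](O)CC[C@]1(C)CCO
F10 | step 3 | (1S,3R)-3-[2-(tert-butyldiphenylsilyloxy)ethyl]-2,2,3-trimethylcyclopentan-1-ol | CC1(C)[C@@H](O)CC[C@]1(C)CCO[Si](c1ccccc1)(c1ccccc1)C(C)(C)C
F11 | step 3 | triflate of F10 | CC1(C)[C@@H](OS(=O)(=O)C(F)(F)F)CC[C@]1(C)CCO[Si](c1ccccc1)(c1ccccc1)C(C)(C)C
F12 | step 3 | [2-[(1R,3R)-3-bromo-1,2,2-trimethylcyclopentyl]ethoxy](tert-butyl)diphenylsilane | CC1(C)[C@H](Br)CC[C@]1(C)CCO[Si](c1ccccc1)(c1ccccc1)C(C)(C)C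
F13 | step 3 | 2-[(1R,3R)-3-bromo-1,2,2-trimethylcyclopentyl]ethan-1-ol | CC1(C)[C@H](Br)CC[C@]1(C)CCO
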